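**Strategy.** The 20-membered ring is opened in the middle of its heteroatom-free (CH2)14 bridge, between the eighth carbon counted from ring B (the dihydroxy ring that carries the ether oxygen between the chain and an OH) and the sixth counted from ring A (the monohydroxy 1,3,5-trisubstituted ring). Both atoms are plain methylenes far from the arenes, so the bond is made as an olefin by macrocyclic ring-closing metathesis of a tris-benzyl diaryl ether bearing a non-8-enyl chain on ring B and a hept-6-enyl chain on ring A, the ether oxygen acting as hinge. One hydrogenation then erases the olefin and the benzyl groups. The diene comes from an Ullmann coupling.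

Key step: step 6

Remark on the chemistry: the target has no stereocentre, and its 20-membered ring is too large for stable planar chirality. It is therefore a single achiral compound and no stereocontrol is needed. Olefin 14 is expected as an E/Z mixture, so its SMILES is written without double-bond geometry.

**Step 1**
Reactants: 1 1-(benzyloxy)-3,5-dibromobenzene; 2 7-bromohept-1-ene
Product: 4 1-(benzyloxy)-3-bromo-5-(hept-6-enyl)benzene, via hept-6-enylzinc bromide 3 (not isolated)
Conditions: 2, Zn dust, I2 (cat.), DMA, 80 °C; then 1 (3 equiv), PdCl2(dppf) (3 mol%), THF/DMA, 50 °C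
Reagents that add atoms: none
Why: Negishi sp2–sp3 cross-coupling of a primary alkylzinc bromide, in which the threefold excess of the symmetrical dibromide and the lower reactivity of the alkylated monobromide should hold the reaction at the mono stage, while the remote terminal olefin and the benzyl ether are not affected.

**Step 2**
Reactants: 5 3,5-bis(benzyloxy)benzyl bromide; 6 8-bromooct-1-ene
Product: 8 1,3-bis(benzyloxy)-5-(non-8-enyl)benzene, via oct-7-enylmagnesium bromide 7 (not isolated)
Conditions: 6, Mg, THF, rt; then 5, Li2CuCl4 (3 mol%), THF, −20 °C to rt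
Reagents that add atoms: none
Why: Copper-catalysed Kochi-type sp3–sp3 coupling of a primary Grignard reagent with a benzylic bromide, the standard entry to 5-alkylresorcinol ethers, which tolerates benzyl ethers and a terminal olefin.

**Step 3**
Reactants: 8 1,3-bis(benzyloxy)-5-(non-8-enyl)benzene
Product: 10 2,4-bis(benzyloxy)-6-(non-8-enyl)benzaldehyde, via aryl iminium chloride 9 (not isolated)
Conditions: POCl3, DMF, 0 to 70 °C; then aq. NaOH, 0 °C
Reagents that add atoms: N,N-dimethylformamide CN(C)C=O; water O
Why: Vilsmeier–Haack formylation, in which the chloroiminium ion should attack the position para to one benzyloxy group and ortho to the other (next to the chain) in preference to the site between the two benzyloxy groups, as is known for 5-alkylresorcinol diethers, and unactivated olefins do not react.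

**Step 4**
Reactants: 10 2,4-bis(benzyloxy)-6-(non-8-enyl)benzaldehyde
Product: 12 2,4-bis(benzyloxy)-6-(non-8-enyl)phenol, via aryl formate 11 (not isolated)
Conditions: 30% aq. H2O2 (1.2 equiv), H2SO4 (cat.), MeOH, 0 °C to rt
Reagents that add atoms: hydrogen peroxide OO
Why: Acid-catalysed Dakin (Baeyer–Villiger-type) oxidation, in which the electron-rich 2,4-dialkoxyaryl group migrates to oxygen and the formate is methanolysed in the pot; hydrogen peroxide without a peracid should leave the isolated terminal olefin alone, which is why mCPBA is avoided.

**Step 5**
Reactants: 12 2,4-bis(benzyloxy)-6-(non-8-enyl)phenol; 4 1-(benzyloxy)-3-bromo-5-(hept-6-enyl)benzene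
Product: 13 1,5-bis(benzyloxy)-2-[3-(benzyloxy)-5-(hept-6-enyl)phenoxy]-3-(non-8-enyl)benzene
Conditions: CuI (10 mol%), picolinic acid (20 mol%), K3PO4, DMSO, 90 °C, Ar
Reagents that add atoms: none
Why: Ullmann-type copper-catalysed diaryl ether synthesis, whose picolinate-ligated copper(I) system is known to arylate 2,6-disubstituted phenols with unactivated aryl bromides and, unlike palladium, does not engage terminal olefins in Heck reactions.

**Step 6**
Reactants: 13 1,5-bis(benzyloxy)-2-[3-(benzyloxy)-5-(hept-6-enyl)phenoxy]-3-(non-8-enyl)benzene
Product: 14 tri-O-benzyl macrocyclic olefin (the 20-membered ring of the target with a C=C bond between bridge carbons 8 and 9 counted from ring B, E/Z mixture)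
Conditions: Grubbs II (7.5 mol%), 1,4-benzoquinone (15 mol%), CH2Cl2 (1 mM, slow addition of 13), 40 °C
Reagents that add atoms: none
Why: The ruthenium benzylidene loads onto either terminal olefin, the resulting alkylidene adds to the second olefin in a [2+2] cycloaddition, and retro-[2+2] of the ruthenacyclobutane releases the ring, with loss of ethylene driving the closure. The closest known reaction type is macrocyclic ring-closing olefin metathesis of α,ω-dienes, well established for unstrained rings of this size. The one ring closed is the 20-membered ring (14 bridge carbons, two carbons of ring B, three of ring A and the ether oxygen), formed end-to-end by joining C8 of the ring-B chain to C6 of the ring-A chain as a C=C bond. No stereocentre is formed, and the E/Z ratio is of no consequence because step 7 saturates the olefin. The step needs cyclisation to win over acyclic diene metathesis oligomerisation, which high dilution with slow addition and the bent diaryl ether hinge (chain ortho to the oxygen on ring B, meta on ring A) should secure. It also needs the olefins to stay in place, which the benzoquinone additive should ensure by suppressing Ru–H olefin migration that would lead to ring-contracted homologues.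

**Step 7**
Reactants: 14 tri-O-benzyl macrocyclic olefin
Product: 15 target macrocyclic triphenol (CNP0173380)
Conditions: H2 (1 atm), 10% Pd/C, EtOAc/MeOH, rt
Reagents that add atoms: none
Why: Heterogeneous catalytic hydrogenation should saturate the disubstituted olefin and hydrogenolyse the three benzyl aryl ethers in the same operation, while the diaryl ether C–O bonds are inert under these conditions.

**Compound list**
1 | 1-(benzyloxy)-3,5-dibromobenzene | Brc1cc(Br)cc(OCc2ccccc2)c1 | starting material
2 | 7-bromohept-1-ene | C=CCCCCCBr | starting material
3 | hept-6-enylzinc bromide | C=CCCCCC[Zn]Br | intermediate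
4 | 1-(benzyloxy)-3-bromo-5-(hept-6-enyl)benzene | C=CCCCCCc1cc(Br)cc(OCc2ccccc2)c1 | intermediate
5 | 3,5-bis(benzyloxy)benzyl bromide | BrCc1cc(OCc2ccccc2)cc(OCc2ccccc2)c1 | starting material
6 | 8-bromooct-1-ene | C=CCCCCCCBr | starting material
7 | oct-7-enylmagnesium bromide | C=CCCCCCC[Mg]Br | intermediate
8 | 1,3-bis(benzyloxy)-5-(non-8-enyl)benzene | C=CCCCCCCCc1cc(OCc2ccccc2)cc(OCc2ccccc2)c1 | intermediate
9 | N-[2,4-bis(benzyloxy)-6-(non-8-enyl)benzylidene]-N-methylmethanaminium chloride | C[N+](C)=Cc1c(CCCCCCCC=C)cc(OCc2ccccc2)cc1OCc1ccccc1.[Cl-] | intermediate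
10 | 2,4-bis(benzyloxy)-6-(non-8-enyl)benzaldehyde | O=Cc1c(CCCCCCCC=C)cc(OCc2ccccc2)cc1OCc1ccccc1 | intermediate
11 | 2,4-bis(benzyloxy)-6-(non-8-enyl)phenyl formate | O=COc1c(CCCCCCCC=C)cc(OCc2ccccc2)cc1OCc1ccccc1 | intermediate
12 | 2,4-bis(benzyloxy)-6-(non-8-enyl)phenol | Oc1c(CCCCCCCC=C)cc(OCc2ccccc2)cc1OCc1ccccc1 | intermediate
13 | 1,5-bis(benzyloxy)-2-[3-(benzyloxy)-5-(hept-6-enyl)phenoxy]-3-(non-8-enyl)benzene | C=CCCCCCCCc1cc(OCc2ccccc2)cc(OCc2ccccc2)c1Oc1cc(CCCCCC=C)cc(OCc2ccccc2)c1 | intermediate
14 | tri-O-benzyl macrocyclic olefin, E/Z mixture (20-membered diaryl ether ring, C=C between bridge carbons 8 and 9 from ring B) | C(c1ccccc1)Oc1cc2cc(c1)Oc1c(OCc3ccccc3)cc(OCc3ccccc3)cc1CCCCCCCC=CCCCCC2 | intermediate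
15 | target macrocyclic triphenol (tetradecamethylene-bridged diaryl ether, CNP0173380) | Oc1cc2cc(c1)Oc1c(O)cc(O)cc1CCCCCCCCCCCCCC2 | target

**Total step count:** 7
**Longest linear sequence:** 6 steps (steps 2, 3, 4, 5, 6, 7)

**Steps most likely to fail**

Step 5. The C–O coupling may stall because the phenolic oxygen of 12 is flanked by two ortho substituents, and the electron-rich phenol may be oxidised under hot copper/base conditions. The fallback sets out from 4. Bromine–lithium exchange (n-BuLi, THF, −78 °C), trapping with B(OiPr)3 and acidic work-up should give 3-(benzyloxy)-5-(hept-6-enyl)phenylboronic acid F1. A Chan–Lam–Evans oxidative coupling of F1 with 12 (Cu(OAc)2, pyridine, 4 Å MS, CH2Cl2, air, rt), a reaction type that accepts 2,6-disubstituted phenols at room temperature, should then come back to the route at 13.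

Step 1. The coupling may run on at the second C–Br bond, and the mono- and dialkylated arenes and recovered 1 are all non-polar and may be hard to separate. The fallback sets out from 1. Mono bromine–lithium exchange (n-BuLi, 1.0 equiv, Et2O, −78 °C) followed by an iodine quench should give 1-(benzyloxy)-3-bromo-5-iodobenzene F2. Negishi coupling of F2 with 3 (Pd(PPh3)4, THF, rt) should then occur only at the C–I bond, so that selectivity rests on halide identity instead of statistics, and comes back to the route at 4.

Step 6. Intermolecular metathesis may compete and give oligomers or cyclic dimers, and olefin migration before ring closure may give ring-contracted homologues. The fallback sets out from 13. Lemieux–Johnson cleavage of both terminal olefins (OsO4 cat., NaIO4, 2,6-lutidine, dioxane/H2O; ozone is avoided because of the electron-rich arenes) should give 8-{3,5-bis(benzyloxy)-2-[3-(benzyloxy)-5-(6-oxohexyl)phenoxy]phenyl}octanal F3. An intramolecular McMurry coupling of F3 (TiCl3(DME)1.5, Zn–Cu, DME, reflux, syringe-pump addition) should then join the same two carbons as a C=C bond by reductive carbonyl coupling and come back to the route at 14.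

**Further compounds**
F1 | step 5 | 3-(benzyloxy)-5-(hept-6-enyl)phenylboronic acid | OB(O)c1cc(CCCCCC=C)cc(OCc2ccccc2)c1
F2 | step 1 | 1-(benzyloxy)-3-bromo-5-iodobenzene | Brc1cc(I)cc(OCc2ccccc2)c1
F3 | step 6 | 8-{3,5-bis(benzyloxy)-2-[3-(benzyloxy)-5-(6-oxohexyl)phenoxy]phenyl}octanal | O=CCCCCCCCc1cc(OCc2ccccc2)cc(OCc2ccccc2)c1Oc1cc(CCCCCC=O)cc(OCc2ccccc2)c1
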